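**Assumption:** the target is taken exactly as the SMILES encodes it: furofuran 7S,8R,7′S,8′R with both aryl groups exo (C7 = guaiacyl-bearing carbon, C7′ = syringyl-bearing carbon, C8/C8′ = ring-fusion carbons) and an erythro (7″S,8″R) glycerol unit on the syringyl oxygen.

## Retrosynthetic overview

1. Hedyotol C ⇐ debenzylation and reductive auxiliary removal of an anti-aldol adduct; the aldol joins aryloxyacetyl imide 19 (from medioresinol benzyl ether 16) to O-benzylvanillin 6 and sets C7″/C8″.
2. Furofuran 16 ⇐ ring B closed last by SN1 cycloetherification of diol 15 (sets C7′); ring A ⇐ Lewis-acid ring contraction of the 4,5-dihydro-1,3-dioxepine 12 to the tetrahydrofuran-3-carbaldehyde 13 (sets C7, C8).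
3. 12 ⇐ acetal 10 (from 6 and cis-butenediol) plus syringaldehyde 8 by a new enantioselective nickel-catalysed alkene–aldehyde–silyl triflate coupling (sets C8′).
4. All three arenes ⇐ catechol: guaiacol → vanillin → 5-bromovanillin → syringaldehyde.
5. Ring order: seven-membered acetal (temporary) → ring A → ring B.

## Route

Step 1
Reactants: 1 catechol
Product: 2 guaiacol (2-methoxyphenol)
Conditions: MeI (0.9 equiv), K2CO3, acetone, reflux; distillation
Reagents that add atoms: iodomethane CI
Why: Williamson mono-O-methylation; catechol is kept in excess so the dimethyl ether stays minor and guaiacol is separated by distillation.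

Step 2
Reactants: 2 guaiacol; 3 glyoxylic acid
Product: 5 vanillin, via 4-hydroxy-3-methoxymandelic acid 4 (not isolated)
Conditions: NaOH, H2O, 25 °C; then CuSO4 (cat.), air, 95 °C; H2SO4 work-up
Reagents that add atoms: none
Why: para-selective hydroxyalkylation of the phenolate by glyoxylate followed by copper-catalysed aerobic oxidative decarboxylation (the technical vanillin sequence); the mandelic stereocentre is destroyed.

Step 3
Reactants: 5 vanillin
Product: 6 4-(benzyloxy)-3-methoxybenzaldehyde (O-benzylvanillin)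
Conditions: BnBr, K2CO3, DMF, 60 °C
Reagents that add atoms: benzyl bromide BrCc1ccccc1
Why: Williamson etherification; benzyl survives every later step and both benzyl groups fall together at the end.

Step 4
Reactants: 5 vanillin
Product: 7 5-bromovanillin (3-bromo-4-hydroxy-5-methoxybenzaldehyde)
Conditions: Br2, MeOH, 0 °C
Reagents that add atoms: bromine BrBr
Why: electrophilic aromatic bromination at the only free position ortho to the phenol.

Step 5
Reactants: 7 5-bromovanillin
Product: 8 syringaldehyde (4-hydroxy-3,5-dimethoxybenzaldehyde)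
Conditions: NaOMe (excess), CuCl (cat.), DMF–MeOH, 110 °C
Reagents that add atoms: sodium methoxide [Na+].[O-]C
Why: copper-catalysed Ullmann-type methoxylation of the aryl bromide, the classical vanillin-to-syringaldehyde conversion.

Step 6
Reactants: 6 O-benzylvanillin; 9 (Z)-but-2-ene-1,4-diol
Product: 10 2-[4-(benzyloxy)-3-methoxyphenyl]-4,7-dihydro-1,3-dioxepine
Conditions: TsOH·H2O (cat.), toluene, reflux, Dean–Stark
Reagents that add atoms: none
Why: acid-catalysed acetalisation with azeotropic water removal; the cis-diol closes the seven-membered acetal, which has a mirror plane and is achiral.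

Step 7
Reactants: 10 dihydrodioxepine acetal (1.5 equiv); 8 syringaldehyde
Product: 12 (5R)-2-[4-(benzyloxy)-3-methoxyphenyl]-5-{[3,5-dimethoxy-4-(triethylsilyloxy)phenyl](triethylsilyloxy)methyl}-4,5-dihydro-1,3-dioxepine (mixture at C2 and at the silyloxy-bearing carbon), via 3,5-dimethoxy-4-(triethylsilyloxy)benzaldehyde 11 (not isolated)
Conditions: Et3SiOTf (1.1 equiv), Et3N, toluene, 0 °C; then 10, Ni(cod)2 (15 mol%), chiral monophosphine (neomenthyldiphenylphosphine type, 30 mol%), Et3SiOTf (1.8 equiv), Et3N (6 equiv), 23 °C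
Reagents that add atoms: triethylsilyl trifluoromethanesulfonate CC[Si](CC)(CC)OS(=O)(=O)C(F)(F)F
Why: Proposed new method: enantioselective desymmetrising three-component coupling of a cis-disubstituted cyclic alkene with an aryl aldehyde and a silyl triflate on zerovalent nickel; the nickel–phosphine complex binds the alkene (made a good acceptor by its two allylic oxygens), silyl-triflate-assisted oxidative cyclisation with 11 forms the C5–C bond and a C6–Ni bond on the same face, the ring leaves only a C7 hydrogen syn to nickel so β-hydride elimination must give the 6,7-enol ether, and Et3N returns zerovalent nickel; the chiral phosphine chooses between the two enantiotopic alkene carbons of 10 and thereby sets C5 (R) (the ligand antipode that gives 5R is used, the C2 and carbinol centres are erased in steps 8 and 10); closest known reactions are the nickel-catalysed alkene–aldehyde–silyl triflate coupling of terminal alkenes and the asymmetric Heck arylation of 4,7-dihydro-1,3-dioxepines.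

Step 8
Reactants: 12 5-substituted 4,5-dihydro-1,3-dioxepine
Product: 13 (2S,3R,4R)-2-[4-(benzyloxy)-3-methoxyphenyl]-4-{[3,5-dimethoxy-4-(triethylsilyloxy)phenyl](triethylsilyloxy)methyl}tetrahydrofuran-3-carbaldehyde (2,3-cis and 3,4-trans)
Conditions: TMSOTf (20 mol%), CH2Cl2, −78 °C, 30 min; Et3N quench at −78 °C
Reagents that add atoms: none
Why: Lewis-acid-mediated ring contraction of a cyclic vinyl acetal (stepwise and ionic: the acetal C–O bond to the enol oxygen ionises and the oxocarbenium/silyl enol ether ion pair recloses through carbon, an intramolecular Mukaiyama-type aldol); the C5 substituent sends the new C–C bond to the opposite face (3,4-trans, allylic strain of the Z-enol ether) and the compact ion-pair collapse gives the kinetic 2,3-cis product, so the aryl group ends trans to the side chain (C7 = S).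

Step 9
Reactants: 13 tetrahydrofuran-3-carbaldehyde
Product: 15 [(2S,3R,4R)-2-[4-(benzyloxy)-3-methoxyphenyl]-4-[hydroxy(4-hydroxy-3,5-dimethoxyphenyl)methyl]tetrahydrofuran-3-yl]methanol (mixture at the carbinol carbon), via bicyclic lactol 14 (not isolated)
Conditions: TBAF (2.5 equiv), THF, 0 → 23 °C; then MeOH, NaBH4, 0 °C
Reagents that add atoms: none
Why: fluoride desilylation gives a basic medium that epimerises the centre α to the aldehyde, and only the 3,4-cis epimer can close to the cis-fused lactol 14, which drains the equilibrium (retro-oxa-Michael opening of ring A would be a disfavoured reverse 5-endo process); borohydride reduction of the lactol then fixes C8 (R) in the diol.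

Step 10
Reactants: 15 diol
Product: 16 4-{(1S,3aR,4S,6aR)-4-[4-(benzyloxy)-3-methoxyphenyl]tetrahydro-1H,3H-furo[3,4-c]furan-1-yl}-2,6-dimethoxyphenol (medioresinol benzylated on the guaiacyl oxygen)
Conditions: camphorsulfonic acid (10 mol%), CH2Cl2, 0 °C
Reagents that add atoms: none
Why: SN1 cycloetherification through the para-quinone methide of the 4-hydroxy-3,5-dimethoxybenzyl alcohol; the primary alcohol adds so that the aryl group lies on the convex face of the cis-fused bicycle, which makes both carbinol epimers converge on C7′ (S), while the less easily ionised benzyloxyaryl ether carbon C7 is untouched under these mild conditions.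

Step 11
Reactants: 17 bromoacetyl bromide
Product: 18 (4R)-4-benzyl-3-(bromoacetyl)-1,3-oxazolidin-2-one
Conditions: (R)-4-benzyl-1,3-oxazolidin-2-one, n-BuLi, THF, −78 °C; then 17
Reagents that add atoms: (R)-4-benzyl-1,3-oxazolidin-2-one (chiral auxiliary) O=C1N[C@H](Cc2ccccc2)CO1
Why: N-acylation of the lithiated oxazolidinone by the acid bromide, which reacts far faster than the alkyl bromide.

Step 12
Reactants: 16 furofuran phenol; 18 bromoacetyl imide
Product: 19 (4R)-4-benzyl-3-[2-(4-{(1S,3aR,4S,6aR)-4-[4-(benzyloxy)-3-methoxyphenyl]tetrahydro-1H,3H-furo[3,4-c]furan-1-yl}-2,6-dimethoxyphenoxy)acetyl]-1,3-oxazolidin-2-one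
Conditions: K2CO3, acetone, 23 °C
Reagents that add atoms: none
Why: Williamson etherification of the only free phenol with an activated α-bromo imide; no stereocentre is involved.

Step 13
Reactants: 19 aryloxyacetyl imide; 6 O-benzylvanillin (1.3 equiv)
Product: 21 (4R)-4-benzyl-3-[(2S,3S)-3-[4-(benzyloxy)-3-methoxyphenyl]-3-hydroxy-2-(aryloxy)propanoyl]-1,3-oxazolidin-2-one (aryloxy = the furofuran-substituted 2,6-dimethoxyphenoxy group of 19), via trimethylsilyl ether 20 (not isolated)
Conditions: MgCl2 (20 mol%), Et3N, TMSCl, EtOAc, 23 °C; then 1 M HCl, THF, 0 °C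
Reagents that add atoms: none
Why: Evans magnesium-halide-catalysed anti-aldol of an N-acyloxazolidinone with a non-enolisable aryl aldehyde; the magnesium-chelated Z-enolate of the (R)-auxiliary is attacked on its Si face (away from the benzyl group) and the anti transition state puts the aldehyde Re face on it, giving the erythro relationship with C8″ and C7″ in the target sense.

Step 14
Reactants: 21 anti-aldol adduct
Product: 22 (1S,2R)-1-[4-(benzyloxy)-3-methoxyphenyl]-2-(4-{(1S,3aR,4S,6aR)-4-[4-(benzyloxy)-3-methoxyphenyl]tetrahydro-1H,3H-furo[3,4-c]furan-1-yl}-2,6-dimethoxyphenoxy)propane-1,3-diol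
Conditions: LiBH4, THF, MeOH (1 equiv), 0 °C
Reagents that add atoms: none
Why: reductive cleavage of the N-acyloxazolidinone to the primary alcohol without touching either stereocentre (the C8″ descriptor changes from S to R only because the ranking of its substituents changes).

Step 15
Reactants: 22 dibenzyl ether
Product: 23 Hedyotol C
Conditions: H2 (1 atm), Pd/C (10%), EtOAc, 23 °C, stopped at full conversion
Reagents that add atoms: none
Why: hydrogenolysis of the two aryl benzyl ethers, which are cleaved much faster than the benzylic alcohol or the furofuran C–O bonds in a neutral solvent.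

## Compound list

1 | catechol | Oc1ccccc1O | starting material
2 | guaiacol | COc1ccccc1O | intermediate
3 | glyoxylic acid | OC(=O)C=O | starting material
4 | 4-hydroxy-3-methoxymandelic acid (racemic, not isolated) | COc1cc(C(O)C(=O)O)ccc1O | intermediate
5 | vanillin | COc1cc(C=O)ccc1O | intermediate
6 | 4-(benzyloxy)-3-methoxybenzaldehyde | COc1cc(C=O)ccc1OCc1ccccc1 | intermediate
7 | 5-bromovanillin | COc1cc(C=O)cc(Br)c1O | intermediate
8 | syringaldehyde | COc1cc(C=O)cc(OC)c1O | intermediate
9 | (Z)-but-2-ene-1,4-diol | OC/C=C\CO | starting material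
10 | 2-[4-(benzyloxy)-3-methoxyphenyl]-4,7-dihydro-1,3-dioxepine | COc1cc(C2OCC=CCO2)ccc1OCc1ccccc1 | intermediate
11 | 3,5-dimethoxy-4-(triethylsilyloxy)benzaldehyde (not isolated) | CC[Si](CC)(CC)Oc1c(OC)cc(C=O)cc1OC | intermediate
12 | (5R)-2-[4-(benzyloxy)-3-methoxyphenyl]-5-{[3,5-dimethoxy-4-(triethylsilyloxy)phenyl](triethylsilyloxy)methyl}-4,5-dihydro-1,3-dioxepine; C2 and the silyloxy-bearing carbon are mixtures | CC[Si](CC)(CC)OC(c1cc(OC)c(O[Si](CC)(CC)CC)c(OC)c1)[C@H]1COC(c2ccc(OCc3ccccc3)c(OC)c2)OC=C1 | intermediate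
13 | (2S,3R,4R)-2-[4-(benzyloxy)-3-methoxyphenyl]-4-{[3,5-dimethoxy-4-(triethylsilyloxy)phenyl](triethylsilyloxy)methyl}tetrahydrofuran-3-carbaldehyde; side-chain carbon a mixture | COc1cc([C@H]2OC[C@@H]([C@H]2C=O)C(O[Si](CC)(CC)CC)c2cc(OC)c(O[Si](CC)(CC)CC)c(OC)c2)ccc1OCc1ccccc1 | intermediate
14 | cis-fused lactol: 4-[4-(benzyloxy)-3-methoxyphenyl]-1-(4-hydroxy-3,5-dimethoxyphenyl)tetrahydro-1H,3H-furo[3,4-c]furan-3-ol, guaiacyl carbon and both ring-fusion carbons as in 16, hemiacetal and syringyl carbons mixtures (not isolated) | COc1cc([C@H]2OC[C@H]3[C@@H]2C(O)OC3c2cc(OC)c(O)c(OC)c2)ccc1OCc1ccccc1 | intermediate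
15 | [(2S,3R,4R)-2-[4-(benzyloxy)-3-methoxyphenyl]-4-[hydroxy(4-hydroxy-3,5-dimethoxyphenyl)methyl]tetrahydrofuran-3-yl]methanol; carbinol carbon a mixture | COc1cc([C@H]2OC[C@@H]([C@@H]2CO)C(O)c2cc(OC)c(O)c(OC)c2)ccc1OCc1ccccc1 | intermediate
16 | 4-{(1S,3aR,4S,6aR)-4-[4-(benzyloxy)-3-methoxyphenyl]tetrahydro-1H,3H-furo[3,4-c]furan-1-yl}-2,6-dimethoxyphenol | COc1cc([C@H]2OC[C@H]3[C@@H]2CO[C@@H]3c2cc(OC)c(O)c(OC)c2)ccc1OCc1ccccc1 | intermediate
17 | bromoacetyl bromide | BrCC(Br)=O | starting material
18 | (4R)-4-benzyl-3-(bromoacetyl)-1,3-oxazolidin-2-one | O=C1N(C(=O)CBr)[C@H](Cc2ccccc2)CO1 | intermediate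
19 | (4R)-4-benzyl-3-[2-(4-{(1S,3aR,4S,6aR)-4-[4-(benzyloxy)-3-methoxyphenyl]tetrahydro-1H,3H-furo[3,4-c]furan-1-yl}-2,6-dimethoxyphenoxy)acetyl]-1,3-oxazolidin-2-one | COc1cc([C@H]2OC[C@H]3[C@@H]2CO[C@@H]3c2cc(OC)c(OCC(=O)N3[C@H](Cc4ccccc4)COC3=O)c(OC)c2)ccc1OCc1ccccc1 | intermediate
20 | trimethylsilyl ether of 21 (not isolated) | COc1cc([C@H]2OC[C@H]3[C@@H]2CO[C@@H]3c2cc(OC)c(O[C@H](C(=O)N3[C@H](Cc4ccccc4)COC3=O)[C@@H](O[Si](C)(C)C)c3ccc(OCc4ccccc4)c(OC)c3)c(OC)c2)ccc1OCc1ccccc1 | intermediate
21 | (4R)-4-benzyl-3-[(2S,3S)-3-[4-(benzyloxy)-3-methoxyphenyl]-3-hydroxy-2-(aryloxy)propanoyl]-1,3-oxazolidin-2-one, aryloxy as in 19 | COc1cc([C@H]2OC[C@H]3[C@@H]2CO[C@@H]3c2cc(OC)c(O[C@H](C(=O)N3[C@H](Cc4ccccc4)COC3=O)[C@@H](O)c3ccc(OCc4ccccc4)c(OC)c3)c(OC)c2)ccc1OCc1ccccc1 | intermediate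
22 | (1S,2R)-1-[4-(benzyloxy)-3-methoxyphenyl]-2-(4-{(1S,3aR,4S,6aR)-4-[4-(benzyloxy)-3-methoxyphenyl]tetrahydro-1H,3H-furo[3,4-c]furan-1-yl}-2,6-dimethoxyphenoxy)propane-1,3-diol | COc1cc([C@H]2OC[C@H]3[C@@H]2CO[C@@H]3c2cc(OC)c(O[C@H](CO)[C@@H](O)c3ccc(OCc4ccccc4)c(OC)c3)c(OC)c2)ccc1OCc1ccccc1 | intermediate
23 | Hedyotol C: (1S,2R)-2-{4-[(1S,3aR,4S,6aR)-4-(4-hydroxy-3-methoxyphenyl)tetrahydro-1H,3H-furo[3,4-c]furan-1-yl]-2,6-dimethoxyphenoxy}-1-(4-hydroxy-3-methoxyphenyl)propane-1,3-diol | COc1cc([C@H]2OC[C@H]3[C@@H]2CO[C@@H]3c2cc(OC)c(O[C@H](CO)[C@@H](O)c3ccc(O)c(OC)c3)c(OC)c2)ccc1O | target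

## Step count and risks

Total steps: 15. Longest linear sequence: 12 (steps 1, 2, 3, 6, 7, 8, 9, 10, 12, 13, 14, 15; the branch through steps 4 and 5 is equally long).

**Step 7 (proposed new coupling).** Internal alkenes are outside the proven scope of the nickel/silyl triflate coupling, the silyl triflate may ionise the aryl acetal of 10, and the sense and level of induction are unknown. Fallback with known chemistry, setting out from 8 and 6 and returning at 12:
- Syringaldehyde 8 is silylated separately (Et3SiCl, imidazole) to give 11 as an isolated compound.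
- But-2-yne-1,4-diol F1 is converted with TMSCl and Et3N into 1,4-bis(trimethylsilyloxy)but-2-yne F2.
- An enantioselective nickel-catalysed reductive coupling of F2 with 11 (Ni(cod)2, chiral N-heterocyclic carbene, Et3SiH, THF) gives, by syn addition, the (E)-allylic silyl ether F3 with a defined carbinol centre (drawn S; either antipode serves).
- Noyori acetalisation of the two trimethylsilyl ethers of F3 with 6 (TMSOTf cat., CH2Cl2, −78 °C) closes the 5-substituted 4,7-dihydro-1,3-dioxepine F4.
- Alkene isomerisation with RuHCl(CO)(PPh3)3 in toluene at 80 °C moves the double bond to the enol ether position. Because the carbinol centre is fixed, the two C5 epimers are diastereomers and are separated; the 5R epimer is 12 as a single carbinol isomer.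

**Step 8 (ring contraction).** The very electron-rich benzylic silyl ether may ionise under TMSOTf in competition with the acetal, and warming would erode the kinetic 2,3-cis selectivity that fixes C7. Fallback from 12, returning at 15:
- Both silyl groups are removed with TBAF to give the phenol–carbinol dihydrodioxepine F5.
- Acetylation (Ac2O, pyridine, DMAP) gives the diacetate F6, whose benzylic C–O bond is deactivated towards ionisation.
- The same TMSOTf ring contraction at −78 °C then gives the aldehyde diacetate F7.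
- K2CO3 in MeOH removes both acetates, epimerises the α-centre and closes lactol 14; NaBH4 in the same flask gives 15.

**Step 13 (anti-aldol).** α-Aryloxy imides are not the usual substrates of the magnesium-catalysed anti-aldol, and diastereoselectivity or conversion with the electron-rich aldehyde may be poor. Fallback from 16, returning at 22:
- 17 is acylated onto the (S)-auxiliary to give (4S)-4-benzyl-3-(bromoacetyl)-1,3-oxazolidin-2-one F8.
- Alkylation of 16 with F8 (K2CO3, acetone) gives the (S)-imide F9.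
- The well-established boron syn-aldol (Bu2BOTf, i-Pr2NEt, CH2Cl2, −78 → 0 °C, then 6) gives the threo (2S,3R) adduct F10, with C8″ already correct.
- Mitsunobu inversion of the benzylic alcohol with 4-nitrobenzoic acid (PPh3, DIAD) gives the erythro (2S,3S) 4-nitrobenzoate F11.
- LiBH4 cleaves the auxiliary and the ester together to give 22.

## Further compounds

F1 | step 7 | but-2-yne-1,4-diol | OCC#CCO
F2 | step 7 | 1,4-bis(trimethylsilyloxy)but-2-yne | C[Si](C)(C)OCC#CCO[Si](C)(C)C
F3 | step 7 | (S,E)-allylic silyl ether: triethyl{(1S,2E)-1-[3,5-dimethoxy-4-(triethylsilyloxy)phenyl]-4-(trimethylsilyloxy)-2-[(trimethylsilyloxy)methyl]but-2-enyloxy}silane | CC[Si](CC)(CC)O[C@@H](c1cc(OC)c(O[Si](CC)(CC)CC)c(OC)c1)/C(CO[Si](C)(C)C)=C/CO[Si](C)(C)C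
F4 | step 7 | 2-[4-(benzyloxy)-3-methoxyphenyl]-5-{(S)-[3,5-dimethoxy-4-(triethylsilyloxy)phenyl](triethylsilyloxy)methyl}-4,7-dihydro-1,3-dioxepine | CC[Si](CC)(CC)O[C@@H](c1cc(OC)c(O[Si](CC)(CC)CC)c(OC)c1)C1=CCOC(c2ccc(OCc3ccccc3)c(OC)c2)OC1
F5 | step 8 | (5R)-2-[4-(benzyloxy)-3-methoxyphenyl]-5-[hydroxy(4-hydroxy-3,5-dimethoxyphenyl)methyl]-4,5-dihydro-1,3-dioxepine | OC(c1cc(OC)c(O)c(OC)c1)[C@H]1COC(c2ccc(OCc3ccccc3)c(OC)c2)OC=C1
F6 | step 8 | diacetate of F5 | CC(=O)OC(c1cc(OC)c(OC(C)=O)c(OC)c1)[C@H]1COC(c2ccc(OCc3ccccc3)c(OC)c2)OC=C1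
F7 | step 8 | (2S,3R,4R)-4-{acetoxy[4-acetoxy-3,5-dimethoxyphenyl]methyl}-2-[4-(benzyloxy)-3-methoxyphenyl]tetrahydrofuran-3-carbaldehyde | COc1cc([C@H]2OC[C@@H]([C@H]2C=O)C(OC(C)=O)c2cc(OC)c(OC(C)=O)c(OC)c2)ccc1OCc1ccccc1
F8 | step 13 | (4S)-4-benzyl-3-(bromoacetyl)-1,3-oxazolidin-2-one | O=C1N(C(=O)CBr)[C@@H](Cc2ccccc2)CO1
F9 | step 13 | (4S)-auxiliary analogue of 19 | COc1cc([C@H]2OC[C@H]3[C@@H]2CO[C@@H]3c2cc(OC)c(OCC(=O)N3[C@@H](Cc4ccccc4)COC3=O)c(OC)c2)ccc1OCc1ccccc1
F10 | step 13 | syn (2S,3R) aldol adduct on the (4S)-auxiliary | COc1cc([C@H]2OC[C@H]3[C@@H]2CO[C@@H]3c2cc(OC)c(O[C@H](C(=O)N3[C@@H](Cc4ccccc4)COC3=O)[C@H](O)c3ccc(OCc4ccccc4)c(OC)c3)c(OC)c2)ccc1OCc1ccccc1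
F11 | step 13 | (2S,3S) 4-nitrobenzoate after Mitsunobu inversion | COc1cc([C@H]2OC[C@H]3[C@@H]2CO[C@@H]3c2cc(OC)c(O[C@H](C(=O)N3[C@@H](Cc4ccccc4)COC3=O)[C@@H](OC(=O)c3ccc(cc3)[N+](=O)[O-])c3ccc(OCc4ccccc4)c(OC)c3)c(OC)c2)ccc1OCc1ccccc1
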